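**Plan**

- Retrosynthetic cuts, in order: C7–C8 of the diene (opens the 19-membered lactone); C2=C3 and the C1–O ester; C19–C20 (side chain); C10–C11 and C12=C13 (west arm); last, both ring bonds of the tetrahydrofuran, C16–C17 and O–C14.
- Forward order of rings: the tetrahydrofuran (O, C14, C15, C16, C17) is made first by a [3+2] annulation of a chiral allylsilane with an α-methyl aldehyde; the epoxide is closed after the side chain is added at C19; the macrocycle is closed last by a Stille coupling, followed by ketone unveiling and one deprotection.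
- Enabling feature: C15 (the OMe carbon) sits between the ring C–O carbon C14 and the unsubstituted CH2 C16, which is bonded to the second C–O carbon C17; OMe is trans to the C14 substituent and the ring is 2,5-cis. This is the imprint of an allylsilane (Si on C14, C15=C16) adding to an aldehyde (C17=O) with 1,2-silyl shift; the silicon left on C15 is a masked hydroxyl.
- Stereochemistry: one C–Si stereocentre set by copper catalysis is relayed to C14, C15 and C17 in the annulation; C18 is bought; C19 follows from C17/C18 (Felkin–Anh); C11 by a chiral Brønsted acid; C4 by an oxazolidinone auxiliary; C22/C23 from (S)-2-chloropropanoate (Cornforth addition, inversion on epoxide closure).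
- Alkene geometry: Still–Gennari olefinations (C2=C3, C12=C13), hydrozirconations (C8=C9, C20=C21) and a purchased (E)-iodoalkene (C6=C7).

Key step: step 5

Remark: macrolide numbering is used (C1 lactone carbonyl to C24 epoxide methyl, ring oxygen between C14 and C17); the C5 carbinol configuration of the C1–C7 fragment is immaterial because C5 ends as the ketone; compounds listed as starting materials are taken to be commercially available.

**Route**

Step 1
Reactants: 1 (Z)-4-(benzyloxy)but-2-en-1-ol; 2 diethyl chlorophosphate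
Product: 3 (Z)-4-(benzyloxy)but-2-en-1-yl diethyl phosphate
Conditions: Et3N, DMAP (cat.), CH2Cl2, 0 °C
Reagents that add atoms: diethyl chlorophosphate (2), CCOP(=O)(Cl)OCC
Why: O-phosphorylation of the primary allylic alcohol (DMAP-catalysed substitution at phosphorus) installs the leaving group for the SN2′ silylation without touching the benzyl ether or the alkene.

Step 2
Reactants: 3 allylic phosphate; 4 2-[dimethyl(phenyl)silyl]-4,4,5,5-tetramethyl-1,3,2-dioxaborolane
Product: 5 (R)-[1-(benzyloxy)but-3-en-2-yl]dimethyl(phenyl)silane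
Conditions: CuCl (5 mol %), chiral six-membered N-heterocyclic carbene ligand from its amidinium salt (5 mol %), NaOMe, THF, 0 °C
Reagents that add atoms: 2-[dimethyl(phenyl)silyl]-4,4,5,5-tetramethyl-1,3,2-dioxaborolane (4), C[Si](C)(c1ccccc1)B1OC(C)(C)C(C)(C)O1
Why: Copper-catalysed enantioselective allylic substitution with a silylboronate (SN2′, γ-selective) should deliver silicon to the carbon bearing CH2OBn with loss of phosphate, the chiral carbene ligand (antipode chosen for the R silane) setting the C–Si stereocentre.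

Step 3
Reactants: 6 methyl (S)-3-hydroxy-2-methylpropanoate; 7 tert-butyl(chloro)dimethylsilane
Product: 8 methyl (S)-3-[(tert-butyldimethylsilyl)oxy]-2-methylpropanoate
Conditions: imidazole, CH2Cl2, rt
Reagents that add atoms: tert-butyl(chloro)dimethylsilane (7), CC(C)(C)[Si](C)(C)Cl
Why: Imidazole-promoted silylation of the primary alcohol; the purchased stereocentre (future C18) is not involved.

Step 4
Reactants: 8 silyloxy ester
Product: 9 (S)-3-[(tert-butyldimethylsilyl)oxy]-2-methylpropanal
Conditions: i-Bu2AlH (1.05 equiv), CH2Cl2, −78 °C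
Reagents that add atoms: none
Why: Partial ester reduction (the tetrahedral aluminium hemiacetal is stable at −78 °C and gives the aldehyde on work-up); the α-stereocentre should survive if the crude aldehyde is used at once.

Step 5
Reactants: 5 (R)-allylsilane; 9 (S)-aldehyde
Product: 10 (2R,3S,5R)-2-[(benzyloxy)methyl]-5-[(S)-1-[(tert-butyldimethylsilyl)oxy]propan-2-yl]-3-[dimethyl(phenyl)silyl]tetrahydrofuran
Conditions: BF3·OEt2 (1.1 equiv), 4 Å molecular sieves, CH2Cl2, −78 °C
Reagents that add atoms: none
Why: Lewis acid-promoted [3+2] annulation of an α-substituted allylsilane with an aldehyde (a Hosomi–Sakurai addition diverted by 1,2-silyl shift): the BF3-bound aldehyde carbon C17 is attacked by the terminal CH2 (C16) of the vinyl group anti to the C–Si bond, silicon bridges C14 and C15 in the resulting cation, and the boron alkoxide opens the bridged ion at C14 while silicon stays on C15. The closest known reaction type is the BF3-mediated annulation of chiral β-alkoxy allylsilanes with aliphatic aldehydes to 2,5-cis-3-silyltetrahydrofurans. The one ring formed (O, C14, C15, C16, C17) closes by anti attack of oxygen on the distal carbon of the three-membered silicon-bridged ion (a five-membered closure with inversion at C14; the four-membered alternative at C15 is not productive). C14 is fixed by stereospecific inversion of the C–Si centre of 5, C15 by the suprafacial silyl shift in the H-inside rotamer (allylic strain), which puts silicon trans to CH2OBn, and C17 by the synclinal open transition state favoured with monodentate BF3, which gives the 2,5-cis ring. The step needs ring closure to outrun desilylative allylation and the silane's facial preference to override the aldehyde's own bias, since C18 requires the anti-Felkin adduct; the bulky PhMe2Si group and low temperature favour closure, and α-methyl-β-silyloxy aldehydes show only a weak Felkin bias toward unhindered allyl nucleophiles.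

Step 6
Reactants: 10 silyl tetrahydrofuran; 11 peracetic acid
Product: 12 (2R,3S,5R)-2-[(benzyloxy)methyl]-5-[(S)-1-[(tert-butyldimethylsilyl)oxy]propan-2-yl]tetrahydrofuran-3-ol
Conditions: KBr, AcOOH, NaOAc, AcOH, 0 °C to rt
Reagents that add atoms: peracetic acid (11), CC(=O)OO
Why: Fleming–Tamao oxidation: ipso-bromodesilylation of the phenyl group, then peracid-induced 1,2-shift of C15 from silicon to oxygen, should convert C–Si into C–OH with retention at C15; no alkene is present and the buffered medium should spare the benzyl and TBS ethers.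

Step 7
Reactants: 12 tetrahydrofuranol; 13 iodomethane
Product: 14 (2R,3S,5R)-2-[(benzyloxy)methyl]-5-[(S)-1-[(tert-butyldimethylsilyl)oxy]propan-2-yl]-3-methoxytetrahydrofuran
Conditions: NaH, MeI, THF, 0 °C to rt
Reagents that add atoms: iodomethane (13), CI
Why: Williamson etherification of the sodium alkoxide fixes the C15 methoxy group; no stereocentre is touched.

Step 8
Reactants: 14 benzyl ether
Product: 15 [(2R,3S,5R)-5-[(S)-1-[(tert-butyldimethylsilyl)oxy]propan-2-yl]-3-methoxytetrahydrofuran-2-yl]methanol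
Conditions: H2 (1 atm), 10% Pd/C, EtOAc, rt
Reagents that add atoms: none
Why: Hydrogenolysis of the benzyl ether frees the C13 hydroxyl while the molecule still has no alkene; silyl and methyl ethers are inert.

Step 9
Reactants: 15 primary alcohol
Product: 16 C13 aldehyde (3-methoxytetrahydrofuran-2-carbaldehyde; ring stereocentres and C18 as in 15)
Conditions: Dess–Martin periodinane, NaHCO3, CH2Cl2, 0 °C
Reagents that add atoms: none
Why: Dess–Martin oxidation under buffered, non-basic conditions should give the α-alkoxy aldehyde without epimerisation at C14 or β-elimination of methanol; it is used directly.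

Step 10
Reactants: 16 aldehyde; 17 ethyl 2-[bis(2,2,2-trifluoroethoxy)phosphoryl]propanoate
Product: 18 ethyl (Z)-3-[(2R,3S,5R)-5-[(S)-1-[(tert-butyldimethylsilyl)oxy]propan-2-yl]-3-methoxytetrahydrofuran-2-yl]-2-methylprop-2-enoate
Conditions: KN(SiMe3)2, 18-crown-6, THF, −78 °C
Reagents that add atoms: ethyl 2-[bis(2,2,2-trifluoroethoxy)phosphoryl]propanoate (17), CCOC(=O)C(C)P(=O)(OCC(F)(F)F)OCC(F)(F)F
Why: Still–Gennari olefination: the electron-poor bis(trifluoroethyl)phosphonate eliminates fast from the kinetic adduct, so the (Z)-2-methylenoate (C14 cis to the ester carbon, as C12=C13 requires) should form, and −78 °C avoids enolisation of the aldehyde.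

Step 11
Reactants: 18 (Z)-enoate
Product: 19 (Z)-allylic alcohol (C11 CH2OH; otherwise as 18)
Conditions: i-Bu2AlH (2.5 equiv), CH2Cl2, −78 °C
Reagents that add atoms: none
Why: 1,2-Reduction of the enoate by the aluminium hydride gives the allylic alcohol with the alkene geometry intact.

Step 12
Reactants: 19 allylic alcohol
Product: 20 (Z)-enal (C11 aldehyde)
Conditions: MnO2, CH2Cl2, rt
Reagents that add atoms: none
Why: MnO2 oxidises the allylic alcohol selectively under neutral conditions, which should keep the isomerisation-prone (Z)-enal intact for immediate use.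

Step 13
Reactants: 20 (Z)-enal; 21 4,4,5,5-tetramethyl-2-(propa-1,2-dien-1-yl)-1,3,2-dioxaborolane
Product: 22 (R,Z)-1-[(2R,3S,5R)-5-[(S)-1-[(tert-butyldimethylsilyl)oxy]propan-2-yl]-3-methoxytetrahydrofuran-2-yl]-2-methylhex-1-en-5-yn-3-ol
Conditions: (R)-3,3′-bis(2,4,6-triisopropylphenyl)-1,1′-binaphthyl-2,2′-diyl hydrogen phosphate (10 mol %), 4 Å molecular sieves, toluene, 0 °C
Reagents that add atoms: 4,4,5,5-tetramethyl-2-(propa-1,2-dien-1-yl)-1,3,2-dioxaborolane (21), C=C=CB1OC(C)(C)C(C)(C)O1
Why: Chiral phosphoric acid-catalysed asymmetric propargylation with an allenylboronate (SE2′ through a six-membered cyclic transition state in which the catalyst bridges boronate oxygen and formyl hydrogen) forms C10–C11 and should set C11 by catalyst control (antipode chosen for 11R), the remote ring stereocentres having little influence.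

Step 14
Reactants: 22 homopropargylic alcohol; 23 4-methoxybenzyl chloride
Product: 24 C11 4-methoxybenzyl ether of 22
Conditions: NaH, PMBCl, Bu4NI (cat.), DMF, 0 °C to rt
Reagents that add atoms: 4-methoxybenzyl chloride (23), COc1ccc(CCl)cc1
Why: Williamson etherification protects the C11 hydroxyl as a PMB ether that can be removed oxidatively at the very end.

Step 15
Reactants: 24 terminal alkyne; 25 tributyltin chloride
Product: 26 alkynylstannane (C8 SnBu3)
Conditions: n-BuLi, THF, −78 °C; then Bu3SnCl
Reagents that add atoms: tributyltin chloride (25), CCCC[Sn](Cl)(CCCC)CCCC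
Why: Deprotonation of the terminal alkyne and trapping with the tin chloride gives the alkynylstannane; ethers and the trisubstituted alkene are inert to the base at −78 °C.

Step 16
Reactants: 26 alkynylstannane
Product: 28 (Z)-alkenylstannane (C8=C9), via stannylalkenylzirconocene 27 (not isolated)
Conditions: Cp2Zr(H)Cl, THF, rt; then H2O
Reagents that add atoms: none
Why: Hydrozirconation–protonolysis: syn addition of Zr–H places zirconium on the tin-bearing carbon and protonolysis with retention leaves tin cis to the chain, i.e. the (Z)-alkenylstannane needed for C8=C9.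

Step 17
Reactants: 28 silyl ether
Product: 29 C19 primary alcohol
Conditions: Bu4NF, THF, 0 °C to rt
Reagents that add atoms: none
Why: Fluoride-mediated cleavage of the only silyl ether frees the C19 hydroxyl; the PMB ether and alkenylstannane are stable.

Step 18
Reactants: 29 primary alcohol
Product: 30 C19 aldehyde
Conditions: Dess–Martin periodinane, NaHCO3, CH2Cl2, 0 °C
Reagents that add atoms: none
Why: Buffered Dess–Martin oxidation to the α-methyl aldehyde should avoid epimerisation at C18 and protodestannylation.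

Step 19
Reactants: 31 methyl (S)-2-chloropropanoate; 32 ethynylmagnesium bromide
Product: 34 (3R,4S)-4-chloropent-1-yn-3-ol, via (S)-2-chloropropanal 33 (not isolated)
Conditions: i-Bu2AlH (1.0 equiv), CH2Cl2, −78 °C; then HC≡CMgBr, THF, −78 to 0 °C
Reagents that add atoms: ethynylmagnesium bromide (32), C#C[Mg]Br
Why: Partial ester reduction followed by Grignard addition to the α-chloro aldehyde: Cornforth (polar Felkin–Anh) addition anti to the C–Cl dipole should give the anti-chlorohydrin, so C22 is set by substrate control from the purchased C23 stereocentre.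

Step 20
Reactants: 34 chlorohydrin; 35 chlorotriethylsilane
Product: 36 triethyl{[(3R,4S)-4-chloropent-1-yn-3-yl]oxy}silane
Conditions: imidazole, CH2Cl2, 0 °C
Reagents that add atoms: chlorotriethylsilane (35), CC[Si](Cl)(CC)CC
Why: Silylation protects the carbinol so that the alkyne can be hydrometalated without elimination.

Step 21
Reactants: 30 C19 aldehyde; 36 silyloxy chloroalkyne
Product: 39 (19R)-allylic alcohol carrying the (22R,23S)-chlorohydrin TES ether side chain, via alkenylzirconocene chloride 37 (not isolated), via alkenylmethylzinc 38 (not isolated)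
Conditions: Cp2Zr(H)Cl, CH2Cl2, rt; Me2Zn, toluene, −65 °C; then 30, 0 °C
Reagents that add atoms: none
Why: Hydrozirconation (syn, terminal) and zirconium-to-zinc transmetalation give an (E)-alkenylzinc that adds 1,2 to the aldehyde; Felkin–Anh attack anti to C17, reinforced by 1,3-anti induction from the ring oxygen, should set C19 with OH syn to the C18 methyl, and stannane, chloride and ethers do not react.

Step 22
Reactants: 39 chlorohydrin TES ether
Product: 41 (19R)-allylic alcohol with the trans-(22R,23R)-epoxide, via chlorohydrin diol 40 (not isolated)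
Conditions: Bu4NF (3 equiv), THF, 0 to 40 °C
Reagents that add atoms: none
Why: Desilylation liberates the C22 alkoxide, which displaces the antiperiplanar C23 chloride (intramolecular Williamson reaction, 3-exo-tet) with inversion at C23 to give the trans-epoxide; the C19 hydroxyl cannot reach the chloride across the E-alkene.

Step 23
Reactants: 17 ethyl 2-[bis(2,2,2-trifluoroethoxy)phosphoryl]propanoate; 42 trimethyltin hydroxide
Product: 43 2-[bis(2,2,2-trifluoroethoxy)phosphoryl]propanoic acid
Conditions: Me3SnOH, 1,2-dichloroethane, 70 °C; then 5% aq. HCl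
Reagents that add atoms: trimethyltin hydroxide (42), C[Sn](C)(C)O
Why: Tin hydroxide-mediated ester hydrolysis is mild enough to cleave the carboxylic ester without attacking the trifluoroethyl phosphonate esters.

Step 24
Reactants: 41 epoxy allylic alcohol; 43 phosphonopropanoic acid
Product: 44 C19 2-[bis(2,2,2-trifluoroethoxy)phosphoryl]propanoate ester of 41
Conditions: DCC, DMAP (cat.), CH2Cl2, 0 °C to rt
Reagents that add atoms: none
Why: Steglich esterification acylates the hindered allylic C19 alcohol with retention (the C–O bond is not activated), installing C1–C2 as a Still–Gennari phosphonate; the epimers at the phosphonate carbon are inconsequential.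

Step 25
Reactants: 45 (E)-3-iodo-2-methylprop-2-en-1-ol
Product: 46 (E)-3-iodo-2-methylprop-2-enal
Conditions: MnO2, CH2Cl2, rt
Reagents that add atoms: none
Why: MnO2 oxidation of the allylic alcohol gives the iodoenal without loss of alkene geometry.

Step 26
Reactants: 46 iodoenal; 47 (R)-4-benzyl-3-propionyloxazolidin-2-one
Product: 48 (R)-4-benzyl-3-[(2R,3R,E)-3-hydroxy-5-iodo-2,4-dimethylpent-4-enoyl]oxazolidin-2-one
Conditions: Bu2BOTf, Et3N, CH2Cl2, −78 to 0 °C; then pH 7 buffer, MeOH, H2O2
Reagents that add atoms: (R)-4-benzyl-3-propionyloxazolidin-2-one (47), CCC(=O)N1[C@H](Cc2ccccc2)COC1=O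
Why: Evans syn-aldol reaction: the (Z)-boron enolate reacts through a Zimmerman–Traxler chair with the auxiliary controlling the enolate face, setting C4 (and the later-oxidised C5) as the syn adduct.

Step 27
Reactants: 48 aldol adduct; 35 chlorotriethylsilane
Product: 49 C5 triethylsilyl ether of 48
Conditions: imidazole, DMF, rt
Reagents that add atoms: chlorotriethylsilane (35), CC[Si](Cl)(CC)CC
Why: Silylation gives the C5 TES ether, chosen because it can later be cleaved and oxidised in one operation in the presence of the PMB ether.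

Step 28
Reactants: 49 silylated imide
Product: 50 (2S,3R,E)-5-iodo-2,4-dimethyl-3-[(triethylsilyl)oxy]pent-4-en-1-ol
Conditions: LiBH4, MeOH (1.1 equiv), THF, 0 °C
Reagents that add atoms: none
Why: Reductive cleavage of the imide releases the primary alcohol and the recoverable auxiliary without epimerising C4 or reducing the alkenyl iodide.

Step 29
Reactants: 50 primary alcohol
Product: 51 (2R,3R,E)-5-iodo-2,4-dimethyl-3-[(triethylsilyl)oxy]pent-4-enal
Conditions: Dess–Martin periodinane, NaHCO3, CH2Cl2, 0 °C
Reagents that add atoms: none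
Why: Buffered Dess–Martin oxidation gives the α-methyl-β-silyloxy aldehyde, used at once to avoid epimerisation at C4.

Step 30
Reactants: 44 phosphonate ester; 51 iodo aldehyde
Product: 52 open-chain (2Z)-enoate carrying the C7 alkenyl iodide and the C8 alkenylstannane
Conditions: KN(SiMe3)2, 18-crown-6, THF, −78 °C
Reagents that add atoms: none
Why: Intermolecular Still–Gennari olefination joins the two halves and should form the (Z)-C2=C3 enoate (C4 cis to the ester carbonyl); the anion is generated at −78 °C and trapped at once so that neither C4 epimerisation nor attack on the vinyl epoxide competes.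

Step 31
Reactants: 52 iodide–stannane
Product: 53 macrolactone with C5 OTES and C11 OPMB
Conditions: Pd2(dba)3 (10 mol %), AsPh3 (40 mol %), i-Pr2NEt, DMF, rt, 1 mM
Reagents that add atoms: none
Why: Stille macrocyclisation: oxidative addition of palladium into the alkenyl iodide, transmetalation from the (Z)-alkenylstannane and reductive elimination form C7–C8 with retention at both alkenes, closing the 19-membered ring as the (6E,8Z)-diene; high dilution and the weakly donating arsine at room temperature should let C–I insertion outpace ionisation of the vinyl epoxide or allylic ester.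

Step 32
Reactants: 53 macrolactone TES ether
Product: 55 C5 ketone with C11 OPMB, via C5 alcohol 54 (not isolated)
Conditions: IBX (3 equiv), DMSO, rt
Reagents that add atoms: none
Why: IBX in DMSO cleaves the TES ether selectively and oxidises the released dienylic alcohol in the same flask, so the δ-hydroxy (Z)-enoate should never accumulate (no translactonisation) and the epimerisable C4 centre next to the new ketone never meets base.

Step 33
Reactants: 55 PMB ether
Product: 56 CNP0117824.1
Conditions: DDQ, CH2Cl2/pH 7 buffer (10:1), 0 °C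
Reagents that add atoms: none
Why: Oxidative PMB cleavage with DDQ (hydride abstraction to an oxocarbenium ion, then hydrolysis) under buffered, near-neutral conditions should free the C11 hydroxyl without touching the vinyl epoxide, the dienone or C4, giving the target.

**Compound list**

1 | (Z)-4-(benzyloxy)but-2-en-1-ol | OC/C=C\COCc1ccccc1 | starting material
2 | diethyl chlorophosphate | CCOP(=O)(Cl)OCC | starting material
3 | (Z)-4-(benzyloxy)but-2-en-1-yl diethyl phosphate | CCOP(=O)(OCC)OC/C=C\COCc1ccccc1 | intermediate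
4 | 2-[dimethyl(phenyl)silyl]-4,4,5,5-tetramethyl-1,3,2-dioxaborolane | C[Si](C)(c1ccccc1)B1OC(C)(C)C(C)(C)O1 | starting material
5 | (R)-[1-(benzyloxy)but-3-en-2-yl]dimethyl(phenyl)silane | C[Si](C)(c1ccccc1)[C@H](C=C)COCc1ccccc1 | intermediate
6 | methyl (S)-3-hydroxy-2-methylpropanoate | COC(=O)[C@@H](C)CO | starting material
7 | tert-butyl(chloro)dimethylsilane | CC(C)(C)[Si](C)(C)Cl | starting material
8 | methyl (S)-3-[(tert-butyldimethylsilyl)oxy]-2-methylpropanoate | COC(=O)[C@@H](C)CO[Si](C)(C)C(C)(C)C | intermediate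
9 | (S)-3-[(tert-butyldimethylsilyl)oxy]-2-methylpropanal | O=C[C@@H](C)CO[Si](C)(C)C(C)(C)C | intermediate
10 | (2R,3S,5R)-2-[(benzyloxy)methyl]-5-[(S)-1-[(tert-butyldimethylsilyl)oxy]propan-2-yl]-3-[dimethyl(phenyl)silyl]tetrahydrofuran (2,5-cis, 2,3-trans) | C[Si](C)(c1ccccc1)[C@H]1C[C@H]([C@@H](C)CO[Si](C)(C)C(C)(C)C)O[C@@H]1COCc1ccccc1 | intermediate
11 | peracetic acid | CC(=O)OO | starting material
12 | (2R,3S,5R)-2-[(benzyloxy)methyl]-5-[(S)-1-[(tert-butyldimethylsilyl)oxy]propan-2-yl]tetrahydrofuran-3-ol | O[C@H]1C[C@H]([C@@H](C)CO[Si](C)(C)C(C)(C)C)O[C@@H]1COCc1ccccc1 | intermediate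
13 | iodomethane | CI | starting material
14 | (2R,3S,5R)-2-[(benzyloxy)methyl]-5-[(S)-1-[(tert-butyldimethylsilyl)oxy]propan-2-yl]-3-methoxytetrahydrofuran | CO[C@H]1C[C@H]([C@@H](C)CO[Si](C)(C)C(C)(C)C)O[C@@H]1COCc1ccccc1 | intermediate
15 | [(2R,3S,5R)-5-[(S)-1-[(tert-butyldimethylsilyl)oxy]propan-2-yl]-3-methoxytetrahydrofuran-2-yl]methanol | CO[C@H]1C[C@H]([C@@H](C)CO[Si](C)(C)C(C)(C)C)O[C@@H]1CO | intermediate
16 | C13 aldehyde: 5-[(S)-1-[(tert-butyldimethylsilyl)oxy]propan-2-yl]-3-methoxytetrahydrofuran-2-carbaldehyde, configuration as in 15 | CO[C@H]1C[C@H]([C@@H](C)CO[Si](C)(C)C(C)(C)C)O[C@@H]1C=O | intermediate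
17 | ethyl 2-[bis(2,2,2-trifluoroethoxy)phosphoryl]propanoate (racemic) | CCOC(=O)C(C)P(=O)(OCC(F)(F)F)OCC(F)(F)F | starting material
18 | ethyl (Z)-3-[(2R,3S,5R)-5-[(S)-1-[(tert-butyldimethylsilyl)oxy]propan-2-yl]-3-methoxytetrahydrofuran-2-yl]-2-methylprop-2-enoate | CO[C@H]1C[C@H]([C@@H](C)CO[Si](C)(C)C(C)(C)C)O[C@@H]1/C=C(/C)C(=O)OCC | intermediate
19 | (Z)-allylic alcohol: C11 CH2OH analogue of 18 | CO[C@H]1C[C@H]([C@@H](C)CO[Si](C)(C)C(C)(C)C)O[C@@H]1/C=C(/C)CO | intermediate
20 | (Z)-enal: C11 aldehyde analogue of 18 | CO[C@H]1C[C@H]([C@@H](C)CO[Si](C)(C)C(C)(C)C)O[C@@H]1/C=C(/C)C=O | intermediate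
21 | 4,4,5,5-tetramethyl-2-(propa-1,2-dien-1-yl)-1,3,2-dioxaborolane | C=C=CB1OC(C)(C)C(C)(C)O1 | starting material
22 | (R,Z)-1-[(2R,3S,5R)-5-[(S)-1-[(tert-butyldimethylsilyl)oxy]propan-2-yl]-3-methoxytetrahydrofuran-2-yl]-2-methylhex-1-en-5-yn-3-ol (11R) | CO[C@H]1C[C@H]([C@@H](C)CO[Si](C)(C)C(C)(C)C)O[C@@H]1/C=C(/C)[C@H](O)CC#C | intermediate
23 | 4-methoxybenzyl chloride | COc1ccc(CCl)cc1 | starting material
24 | C11 4-methoxybenzyl ether of 22 | CO[C@H]1C[C@H]([C@@H](C)CO[Si](C)(C)C(C)(C)C)O[C@@H]1/C=C(/C)[C@H](OCc1ccc(OC)cc1)CC#C | intermediate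
25 | tributyltin chloride | CCCC[Sn](Cl)(CCCC)CCCC | starting material
26 | alkynylstannane: 24 with SnBu3 on the alkyne terminus C8 | CO[C@H]1C[C@H]([C@@H](C)CO[Si](C)(C)C(C)(C)C)O[C@@H]1/C=C(/C)[C@H](OCc1ccc(OC)cc1)CC#C[Sn](CCCC)(CCCC)CCCC | intermediate
27 | stannylalkenylzirconocene chloride formed in situ (Zr and Sn both on C8, Sn cis to C10; cyclopentadienyl rings drawn σ-bound) | CO[C@H]1C[C@H]([C@@H](C)CO[Si](C)(C)C(C)(C)C)O[C@@H]1/C=C(/C)[C@H](OCc1ccc(OC)cc1)C/C=C(\[Sn](CCCC)(CCCC)CCCC)[Zr](Cl)(C1C=CC=C1)C1C=CC=C1 | intermediate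
28 | (8Z)-alkenylstannane with C11 OPMB and C19 OTBS | CO[C@H]1C[C@H]([C@@H](C)CO[Si](C)(C)C(C)(C)C)O[C@@H]1/C=C(/C)[C@H](OCc1ccc(OC)cc1)C/C=C\[Sn](CCCC)(CCCC)CCCC | intermediate
29 | C19 primary alcohol derived from 28 | CO[C@H]1C[C@H]([C@@H](C)CO)O[C@@H]1/C=C(/C)[C@H](OCc1ccc(OC)cc1)C/C=C\[Sn](CCCC)(CCCC)CCCC | intermediate
30 | C19 aldehyde derived from 29 | CO[C@H]1C[C@H]([C@@H](C)C=O)O[C@@H]1/C=C(/C)[C@H](OCc1ccc(OC)cc1)C/C=C\[Sn](CCCC)(CCCC)CCCC | intermediate
31 | methyl (S)-2-chloropropanoate | COC(=O)[C@@H](Cl)C | starting material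
32 | ethynylmagnesium bromide | C#C[Mg]Br | starting material
33 | (S)-2-chloropropanal formed in situ | O=C[C@@H](Cl)C | intermediate
34 | (3R,4S)-4-chloropent-1-yn-3-ol | C#C[C@@H](O)[C@@H](Cl)C | intermediate
35 | chlorotriethylsilane | CC[Si](Cl)(CC)CC | starting material
36 | triethyl{[(3R,4S)-4-chloropent-1-yn-3-yl]oxy}silane | C#C[C@@H](O[Si](CC)(CC)CC)[C@@H](Cl)C | intermediate
37 | (E)-alkenylzirconocene chloride formed in situ from 36 (cyclopentadienyl rings drawn σ-bound) | Cl[Zr](C1C=CC=C1)(C1C=CC=C1)/C=C/[C@@H](O[Si](CC)(CC)CC)[C@@H](Cl)C | intermediate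
38 | (E)-alkenyl(methyl)zinc formed in situ from 37 | C[Zn]/C=C/[C@@H](O[Si](CC)(CC)CC)[C@@H](Cl)C | intermediate
39 | (19R,20E)-allylic alcohol with (22R)-OTES and (23S)-Cl, C8 stannane, C11 OPMB | CO[C@H]1C[C@H]([C@@H](C)[C@H](O)/C=C/[C@@H](O[Si](CC)(CC)CC)[C@@H](Cl)C)O[C@@H]1/C=C(/C)[C@H](OCc1ccc(OC)cc1)C/C=C\[Sn](CCCC)(CCCC)CCCC | intermediate
40 | chlorohydrin diol formed in situ (C19 OH, C22 OH, C23 Cl) | CO[C@H]1C[C@H]([C@@H](C)[C@H](O)/C=C/[C@@H](O)[C@@H](Cl)C)O[C@@H]1/C=C(/C)[C@H](OCc1ccc(OC)cc1)C/C=C\[Sn](CCCC)(CCCC)CCCC | intermediate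
41 | (19R,20E)-allylic alcohol with trans-(22R,23R)-epoxide, C8 stannane, C11 OPMB | CO[C@H]1C[C@H]([C@@H](C)[C@H](O)/C=C/[C@H]2O[C@@H]2C)O[C@@H]1/C=C(/C)[C@H](OCc1ccc(OC)cc1)C/C=C\[Sn](CCCC)(CCCC)CCCC | intermediate
42 | trimethyltin hydroxide | C[Sn](C)(C)O | starting material
43 | 2-[bis(2,2,2-trifluoroethoxy)phosphoryl]propanoic acid (racemic) | CC(C(=O)O)P(=O)(OCC(F)(F)F)OCC(F)(F)F | intermediate
44 | C19 2-[bis(2,2,2-trifluoroethoxy)phosphoryl]propanoate ester of 41 | CO[C@H]1C[C@H]([C@@H](C)[C@H](OC(=O)C(C)P(=O)(OCC(F)(F)F)OCC(F)(F)F)/C=C/[C@H]2O[C@@H]2C)O[C@@H]1/C=C(/C)[C@H](OCc1ccc(OC)cc1)C/C=C\[Sn](CCCC)(CCCC)CCCC | intermediate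
45 | (E)-3-iodo-2-methylprop-2-en-1-ol | I/C=C(\C)CO | starting material
46 | (E)-3-iodo-2-methylprop-2-enal | I/C=C(\C)C=O | intermediate
47 | (R)-4-benzyl-3-propionyloxazolidin-2-one | CCC(=O)N1[C@H](Cc2ccccc2)COC1=O | starting material
48 | (R)-4-benzyl-3-[(2R,3R,E)-3-hydroxy-5-iodo-2,4-dimethylpent-4-enoyl]oxazolidin-2-one | I/C=C(\C)[C@H](O)[C@@H](C)C(=O)N1[C@H](Cc2ccccc2)COC1=O | intermediate
49 | triethylsilyl ether of 48 | I/C=C(\C)[C@H](O[Si](CC)(CC)CC)[C@@H](C)C(=O)N1[C@H](Cc2ccccc2)COC1=O | intermediate
50 | (2S,3R,E)-5-iodo-2,4-dimethyl-3-[(triethylsilyl)oxy]pent-4-en-1-ol | I/C=C(\C)[C@H](O[Si](CC)(CC)CC)[C@@H](C)CO | intermediate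
51 | (2R,3R,E)-5-iodo-2,4-dimethyl-3-[(triethylsilyl)oxy]pent-4-enal | I/C=C(\C)[C@H](O[Si](CC)(CC)CC)[C@@H](C)C=O | intermediate
52 | open-chain (2Z)-enoate: C19 ester of the C1–C7 acid (C5 OTES, C7 iodide) with the C8 (Z)-alkenylstannane | I/C=C(\C)[C@H](O[Si](CC)(CC)CC)[C@@H](C)/C=C(/C)C(=O)O[C@H](/C=C/[C@H]1O[C@@H]1C)[C@H](C)[C@H]1C[C@H](OC)[C@H](O1)/C=C(/C)[C@H](OCc1ccc(OC)cc1)C/C=C\[Sn](CCCC)(CCCC)CCCC | intermediate
53 | macrolactone with C5 OTES and C11 OPMB | CO[C@H]1C[C@H]2O[C@@H]1/C=C(/C)[C@H](OCc1ccc(OC)cc1)C/C=C\C=C(/C)[C@H](O[Si](CC)(CC)CC)[C@@H](C)/C=C(/C)C(=O)O[C@H](/C=C/[C@H]1O[C@@H]1C)[C@@H]2C | intermediate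
54 | macrolactone C5 alcohol formed in situ (C11 OPMB) | CO[C@H]1C[C@H]2O[C@@H]1/C=C(/C)[C@H](OCc1ccc(OC)cc1)C/C=C\C=C(/C)[C@H](O)[C@@H](C)/C=C(/C)C(=O)O[C@H](/C=C/[C@H]1O[C@@H]1C)[C@@H]2C | intermediate
55 | C11 4-methoxybenzyl ether of the target (C5 ketone) | CO[C@H]1C[C@H]2O[C@@H]1/C=C(/C)[C@H](OCc1ccc(OC)cc1)C/C=C\C=C(/C)C(=O)[C@@H](C)/C=C(/C)C(=O)O[C@H](/C=C/[C@H]1O[C@@H]1C)[C@@H]2C | intermediate
56 | CNP0117824.1 | CO[C@H]1C[C@H]2O[C@@H]1/C=C(/C)[C@H](O)C/C=C\C=C(/C)C(=O)[C@@H](C)/C=C(/C)C(=O)O[C@H](/C=C/[C@H]1O[C@@H]1C)[C@@H]2C | target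

**Step count and risks**

Total step count: 33. Longest linear sequence: 23 steps (steps 1, 2, 5–18, 21, 22, 24, 30–33).

Steps most likely to fail:

1. Step 5. The aldehyde may be attacked with poor facial selectivity, because the silane's 2,5-cis preference has to override the Felkin preference of the α-methyl aldehyde, or desilylative allylation may outrun ring closure. The fallback sets out from 5 and comes back at 10; it removes the aldehyde stereocentre from the annulation and sets C18 afterwards. Silane 5 is annulated under the same BF3 conditions with methacrolein (achiral, so only the silane's preference operates) to give the 5-isopropenyl silyl tetrahydrofuran F1. Hydroboration–oxidation of this 1,1-disubstituted allylic ether (9-BBN, then NaOH/H2O2) gives the C19 primary alcohol F2 with C18 set from C17. Silylation with TBSCl and imidazole then gives 10.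

2. Step 21. Chelation of zinc by the ring oxygen may compete with Felkin–Anh addition and erode the selectivity at C19. The fallback sets out from 39 (as the C19 epimer mixture) and comes back at 39; it sets C19 by reagent-controlled reduction. The mixture is oxidised with buffered Dess–Martin periodinane to the C19 enone F3, which is reduced with the (R)-2-methyl oxazaborolidine catalyst and catecholborane at low temperature (Corey–Bakshi–Shibata reduction, alkenyl group in the large-group position, antipode confirmed on a model) to give 39. Neutral conditions are kept throughout because C18 is α to the ketone.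

3. Step 31. Palladium may ionise the vinyl epoxide or the allylic ester, or oligomerisation may compete with ring closure. The fallback sets out from 44 (together with 50) and comes back at 53; it changes the ring-closing bond. Stannane 44 and iodide 50 are coupled intermolecularly without palladium using copper thiophene-2-carboxylate, Cu(O2CC4H3S), in NMP to give the open-chain (6E,8Z)-dienyl alcohol F4. Buffered Dess–Martin oxidation gives the C3 aldehyde F5, and an intramolecular Still–Gennari olefination (KN(SiMe3)2, 18-crown-6, THF, high dilution, −78 °C) closes the ring at C2=C3 to give 53.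

Further compounds
F1 | step 5 | (2R,3S,5R)-2-[(benzyloxy)methyl]-3-[dimethyl(phenyl)silyl]-5-(prop-1-en-2-yl)tetrahydrofuran | C[Si](C)(c1ccccc1)[C@H]1C[C@H](C(C)=C)O[C@@H]1COCc1ccccc1
F2 | step 5 | C19 primary alcohol corresponding to 10 without the TBS group | C[Si](C)(c1ccccc1)[C@H]1C[C@H]([C@@H](C)CO)O[C@@H]1COCc1ccccc1
F3 | step 21 | C19 enone corresponding to 39 | CO[C@H]1C[C@H]([C@@H](C)C(=O)/C=C/[C@@H](O[Si](CC)(CC)CC)[C@@H](Cl)C)O[C@@H]1/C=C(/C)[C@H](OCc1ccc(OC)cc1)C/C=C\[Sn](CCCC)(CCCC)CCCC
F4 | step 31 | open-chain (6E,8Z)-dienyl C3 alcohol carrying the C19 phosphonopropanoate | CO[C@H]1C[C@H]([C@@H](C)[C@H](OC(=O)C(C)P(=O)(OCC(F)(F)F)OCC(F)(F)F)/C=C/[C@H]2O[C@@H]2C)O[C@@H]1/C=C(/C)[C@H](OCc1ccc(OC)cc1)C/C=C\C=C(/C)[C@H](O[Si](CC)(CC)CC)[C@@H](C)CO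
F5 | step 31 | C3 aldehyde corresponding to F4 | CO[C@H]1C[C@H]([C@@H](C)[C@H](OC(=O)C(C)P(=O)(OCC(F)(F)F)OCC(F)(F)F)/C=C/[C@H]2O[C@@H]2C)O[C@@H]1/C=C(/C)[C@H](OCc1ccc(OC)cc1)C/C=C\C=C(/C)[C@H](O[Si](CC)(CC)CC)[C@@H](C)C=O
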